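**Strategy.** The tetronic acid ring is opened at two bonds, O1–C5 and C2–C3, so that the O1–C2(=O) unit becomes carbon dioxide and the rest an open-chain ethyl ketone carrying a tosylate at the future C5. In the key step the kinetic lithium enolate (future C3) captures CO2 and the β-keto carboxylate so formed displaces the tosylate through oxygen with inversion; ring and (R) stereocentre arise together. The step exploits the 1,3 relationship of a nucleophilic C3 and an electrophilic C5 across the C4 carbonyl of the butenolide ring. The (S)-tosylate comes from an ambliofuran-derived dienone by asymmetric epoxidation and palladium-catalysed hydrogenolysis.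

Key step: step 8

Remark: 3-(chloromethyl)furan is taken as purchasable (otherwise one step from furan-3-ylmethanol); the target is drawn as its 4-hydroxy enol tautomer. Locants for compounds 8–13 are those of the heptadecane chain (C3 = ketone, C4 = future ring C5).

**Step 1**
Reactants: 1 3-(chloromethyl)furan; 2 (2E,6E)-farnesyl bromide
Product: 4 ambliofuran, via (furan-3-ylmethyl)magnesium chloride 3 (not isolated)
Conditions: Mg, THF, 0 °C to rt; then 2, Li2CuCl4 (3 mol %), THF, 0 °C
Reagents that add atoms: none
Why: Copper-catalysed sp3–sp3 coupling of a primary allylic bromide with a heterobenzylic Grignard reagent (Kochi-type, Li2CuCl4) should take place at the primary allylic carbon without transposition, keeping both E alkenes and bonding through the furylmethyl carbon.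

**Step 2**
Reactants: 4 ambliofuran
Product: 5 (2E,6E,10E)-13-(furan-3-yl)-2,6,10-trimethyltrideca-2,6,10-trien-1-ol
Conditions: SeO2 (0.3 equiv), t-BuOOH (3 equiv), salicylic acid (0.1 equiv), CH2Cl2, 0 °C to rt
Reagents that add atoms: tert-butyl hydroperoxide, CC(C)(C)OO
Why: Riley allylic oxidation (ene reaction, then [2,3]-sigmatropic shift) should attack the terminal isopropylidene unit at its E methyl group to give the E primary allylic alcohol, the catalytic variant being mild enough for the furan; any enal 6 formed by over-oxidation is pooled into step 3.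

**Step 3**
Reactants: 5 allylic alcohol
Product: 6 (2E,6E,10E)-13-(furan-3-yl)-2,6,10-trimethyltrideca-2,6,10-trienal
Conditions: MnO2 (activated, excess), CH2Cl2, rt
Reagents that add atoms: none
Why: Activated MnO2 oxidises only the allylic primary alcohol and should leave the furan, the isolated alkenes and the alkene geometry untouched.

**Step 4**
Reactants: 6 enal; 7 diethyl (2-oxobutyl)phosphonate
Product: 8 (4E,6E,10E,14E)-17-(furan-3-yl)-6,10,14-trimethylheptadeca-4,6,10,14-tetraen-3-one
Conditions: LiCl, i-Pr2NEt, MeCN, rt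
Reagents that add atoms: none
Why: Horner–Wadsworth–Emmons olefination under Masamune–Roush conditions should give the E enone from the α-branched enal under mild base.

**Step 5**
Reactants: 8 dienone
Product: 9 (4S,5R,6E,10E,14E)-4,5-epoxy-17-(furan-3-yl)-6,10,14-trimethylheptadeca-6,10,14-trien-3-one (trans epoxide)
Conditions: La(O-i-Pr)3 (10 mol %), (R)-BINOL (10 mol %), Ph3As=O (10 mol %), t-BuOOH, 4 Å MS, THF, rt
Reagents that add atoms: tert-butyl hydroperoxide, CC(C)(C)OO
Why: Lanthanum–BINOL-catalysed asymmetric nucleophilic epoxidation (Weitz–Scheffer type) adds the peroxide 1,4 to the enone and closes to the trans α,β-epoxide, the (R)-BINOL complex being expected to give the (4S,5R) isomer (sense to be confirmed on 10 by Mosher analysis, the other BINOL enantiomer being used if it is opposite), while the isolated alkenes and the furan do not react with a nucleophilic peroxide.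

**Step 6**
Reactants: 9 epoxy ketone
Product: 10 (4S,6E,10E,14E)-17-(furan-3-yl)-4-hydroxy-6,10,14-trimethylheptadeca-6,10,14-trien-3-one
Conditions: Pd2(dba)3·CHCl3 (2.5 mol %), n-Bu3P (10 mol %), HCO2H, Et3N, dioxane, rt
Reagents that add atoms: none
Why: Tsuji-type hydrogenolysis of an alkenyl oxirane: zerovalent palladium ionises the allylic C5–O bond, formate gives a palladium hydride that is delivered to the carbon that carried the oxygen, so the homoallylic alcohol should form with the E C6=C7 alkene in place, and C4, which lies outside the π-allyl unit, keeps its oxygen and its (S) configuration.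

**Step 7**
Reactants: 10 hydroxy ketone
Product: 11 (4S,6E,10E,14E)-17-(furan-3-yl)-6,10,14-trimethyl-3-oxoheptadeca-6,10,14-trien-4-yl 4-methylbenzenesulfonate
Conditions: Ts2O, pyridine, CH2Cl2, 0 °C
Reagents that add atoms: p-toluenesulfonic anhydride, Cc1ccc(cc1)S(=O)(=O)OS(=O)(=O)c1ccc(C)cc1
Why: O-Sulfonylation with the anhydride and a weak base does not touch the C–O bond, so (S) is retained, and the absence of chloride excludes SN2 exchange at the activated α-keto carbon; an arenesulfonate is chosen because it has no acidic α-hydrogen.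

**Step 8**
Reactants: 11 (S)-tosyloxy ketone
Product: 14 (5R)-5-[(2E,6E,10E)-13-(furan-3-yl)-2,6,10-trimethyltrideca-2,6,10-trien-1-yl]-4-hydroxy-3-methylfuran-2(5H)-one, via lithium enolate 12 (not isolated), via lithium keto carboxylate 13 (not isolated)
Conditions: LiN(i-Pr)2 (1.1 equiv), THF, −78 °C, 11 added to the base; transfer into CO2-saturated THF, −78 °C; DMPU, warm to 40 °C; aq. citric acid
Reagents that add atoms: carbon dioxide, O=C=O
Why: Proposed new method: LiN(i-Pr)2 should remove a proton from the unhindered ethyl CH2 (future C3) rather than from the hindered, oxygen-bearing methine, as it does with α-silyloxy and α-acyloxy ethyl ketones, and the enolate 12 adds through carbon to CO2 (new C2–C3 bond) to give the β-keto carboxylate 13, whose carboxylate oxygen then displaces the tosylate (new O1–C5 bond) before the β-keto lactone enolises to the tetronic acid. The closest known reaction types are the carboxylation of ketone lithium enolates with CO2 and the silver-catalysed carboxylation–cyclisation of conjugated ynones with CO2 to 5-ylidene tetronic acids, in which CO2 likewise supplies O1 and C2; the alkyne acceptor is replaced here by an sp3 sulfonate. The butenolide ring closes in the 5-exo-tet mode. C5 is controlled by the substrate: SN2 displacement inverts the (S)-tosylate to the (R) centre. The step needs enolisation away from the tosyloxy carbon, secured by the kinetic base at −78 °C with inverse addition and by the absence of strong base after carboxylation (the only acidic C–H of 13 lies between its two carbonyl groups), and it needs O- rather than C-attack at C5, secured by the five-membered lactone being far easier to close than a cyclopropanone.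

**Compound list**
1 | 3-(chloromethyl)furan | ClCc1ccoc1 | starting material
2 | (2E,6E)-farnesyl bromide | CC(C)=CCC/C(C)=C/CC/C(C)=C/CBr | starting material
3 | (furan-3-ylmethyl)magnesium chloride | Cl[Mg]Cc1ccoc1 | intermediate
4 | ambliofuran, 3-[(3E,7E)-4,8,12-trimethyltrideca-3,7,11-trien-1-yl]furan | CC(C)=CCC/C(C)=C/CC/C(C)=C/CCc1ccoc1 | intermediate
5 | (2E,6E,10E)-13-(furan-3-yl)-2,6,10-trimethyltrideca-2,6,10-trien-1-ol | OC/C(C)=C/CC/C(C)=C/CC/C(C)=C/CCc1ccoc1 | intermediate
6 | (2E,6E,10E)-13-(furan-3-yl)-2,6,10-trimethyltrideca-2,6,10-trienal | O=C/C(C)=C/CC/C(C)=C/CC/C(C)=C/CCc1ccoc1 | intermediate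
7 | diethyl (2-oxobutyl)phosphonate | CCC(=O)CP(=O)(OCC)OCC | starting material
8 | (4E,6E,10E,14E)-17-(furan-3-yl)-6,10,14-trimethylheptadeca-4,6,10,14-tetraen-3-one | CCC(=O)/C=C/C(C)=C/CC/C(C)=C/CC/C(C)=C/CCc1ccoc1 | intermediate
9 | (4S,5R,6E,10E,14E)-4,5-epoxy-17-(furan-3-yl)-6,10,14-trimethylheptadeca-6,10,14-trien-3-one | CCC(=O)[C@H]1O[C@@H]1/C(C)=C/CC/C(C)=C/CC/C(C)=C/CCc2ccoc2 | intermediate
10 | (4S,6E,10E,14E)-17-(furan-3-yl)-4-hydroxy-6,10,14-trimethylheptadeca-6,10,14-trien-3-one | CCC(=O)[C@@H](O)C/C(C)=C/CC/C(C)=C/CC/C(C)=C/CCc1ccoc1 | intermediate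
11 | (4S,6E,10E,14E)-17-(furan-3-yl)-6,10,14-trimethyl-3-oxoheptadeca-6,10,14-trien-4-yl 4-methylbenzenesulfonate | CCC(=O)[C@@H](OS(=O)(=O)c1ccc(C)cc1)C/C(C)=C/CC/C(C)=C/CC/C(C)=C/CCc2ccoc2 | intermediate
12 | lithium enolate of 11, enolised toward the ethyl group (Z drawn, geometry without consequence) | C/C=C(\O[Li])[C@@H](OS(=O)(=O)c1ccc(C)cc1)C/C(C)=C/CC/C(C)=C/CC/C(C)=C/CCc2ccoc2 | intermediate
13 | lithium (4S,6E,10E,14E)-17-(furan-3-yl)-2,6,10,14-tetramethyl-3-oxo-4-(tosyloxy)heptadeca-6,10,14-trienoate (both C2 epimers) | CC(C(=O)O[Li])C(=O)[C@@H](OS(=O)(=O)c1ccc(C)cc1)C/C(C)=C/CC/C(C)=C/CC/C(C)=C/CCc2ccoc2 | intermediate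
14 | (5R)-5-[(2E,6E,10E)-13-(furan-3-yl)-2,6,10-trimethyltrideca-2,6,10-trien-1-yl]-4-hydroxy-3-methylfuran-2(5H)-one (CNP0244252.4) | CC1=C(O)[C@@H](C/C(C)=C/CC/C(C)=C/CC/C(C)=C/CCc2ccoc2)OC1=O | target

Total step count: 8. Longest linear sequence: 8 steps (1 and 2 to 14).

**Steps most likely to fail**

Step 8 (proposed new method). The risks are partial enolisation toward the tosyloxy-bearing carbon, which would erode the configuration or open a Favorskii-type closure, and slow ring closure followed by decarboxylation on work-up. The fallback uses known chemistry, sets out from 8 and returns at 14. Dienone 8 is epoxidised with the (S)-BINOL form of the step 5 catalyst to the (4R,5S)-epoxy ketone F1, which is hydrogenolysed as in step 6 to the (4R)-hydroxy ketone F2. Acylation with methyl chloroformate and pyridine gives the methyl carbonate F3. Kinetic enolisation on the ethyl side (LiN(SiMe3)2, THF, −78 to 0 °C) then lets the enolate attack the carbonate carbonyl in an intramolecular Claisen (Dieckmann-type) acylation, the established route from α-hydroxy ketone carbonates to tetronic acids. Methoxide leaves, the C–O bond at the stereocentre is never broken, and the (R) centre of F3 is carried into 14.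

Step 6. The risks are hydride delivery to the distal terminus of the π-allyl intermediate, which would give the allylic alcohol, and syn–anti isomerisation of that intermediate with loss of the E geometry. The fallback sets out from 5 and returns at 10. Alcohol 5 is converted (CBr4, PPh3, CH2Cl2, 0 °C) into the allylic bromide (2E,6E,10E)-1-bromo-13-(furan-3-yl)-2,6,10-trimethyltrideca-2,6,10-triene F4. The glycolate imide (R)-4-benzyl-3-[(4-methoxybenzyloxy)acetyl]oxazolidin-2-one F5 is made from (R)-4-benzyloxazolidin-2-one, n-BuLi and (4-methoxybenzyloxy)acetyl chloride. Its sodium enolate (NaN(SiMe3)2, THF, −78 to −45 °C) is alkylated with F4 in an Evans-type auxiliary-controlled alkylation to give the (2S)-alkylated imide F6. Transamidation (MeONHMe·HCl, AlMe3) gives the Weinreb amide F7, and EtMgBr then gives the PMB-protected ketone F8. Removal of the PMB group (DDQ, CH2Cl2, pH 7 buffer, 0 °C) leads to 10.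

Step 5. The risks are peroxide attack at the γ,δ-bond and low facial selectivity on an aliphatic dienone. The fallback sets out from 8 and returns at 9. Enone 8 is reduced 1,2 with (S)-Me-CBS oxazaborolidine and catecholborane to the (3R)-dienol F9. Sharpless asymmetric epoxidation (Ti(O-i-Pr)4, D-(−)-diisopropyl tartrate, t-BuOOH, 4 Å MS, CH2Cl2, −20 °C) is hydroxyl-directed to the allylic C4=C5 bond only and should give the (3R,4R,5R)-epoxy alcohol F10 as the matched erythro product. The tartrate fixes the epoxide configuration even if the reduction is imperfect. Dess–Martin oxidation (NaHCO3, CH2Cl2) then gives 9.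

**Further compounds**
F1 | step 8 | (4R,5S,6E,10E,14E)-4,5-epoxy-17-(furan-3-yl)-6,10,14-trimethylheptadeca-6,10,14-trien-3-one | CCC(=O)[C@@H]1O[C@H]1/C(C)=C/CC/C(C)=C/CC/C(C)=C/CCc2ccoc2
F2 | step 8 | (4R,6E,10E,14E)-17-(furan-3-yl)-4-hydroxy-6,10,14-trimethylheptadeca-6,10,14-trien-3-one | CCC(=O)[C@H](O)C/C(C)=C/CC/C(C)=C/CC/C(C)=C/CCc1ccoc1
F3 | step 8 | methyl (4R,6E,10E,14E)-17-(furan-3-yl)-6,10,14-trimethyl-3-oxoheptadeca-6,10,14-trien-4-yl carbonate | CCC(=O)[C@H](OC(=O)OC)C/C(C)=C/CC/C(C)=C/CC/C(C)=C/CCc1ccoc1
F4 | step 6 | (2E,6E,10E)-1-bromo-13-(furan-3-yl)-2,6,10-trimethyltrideca-2,6,10-triene | BrC/C(C)=C/CC/C(C)=C/CC/C(C)=C/CCc1ccoc1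
F5 | step 6 | (R)-4-benzyl-3-[(4-methoxybenzyloxy)acetyl]oxazolidin-2-one | COc1ccc(COCC(=O)N2[C@H](Cc3ccccc3)COC2=O)cc1
F6 | step 6 | (R)-4-benzyl-3-[(2S,4E,8E,12E)-15-(furan-3-yl)-2-(4-methoxybenzyloxy)-4,8,12-trimethylpentadeca-4,8,12-trienoyl]oxazolidin-2-one | O=C(N1[C@H](Cc2ccccc2)COC1=O)[C@@H](OCc1ccc(OC)cc1)C/C(C)=C/CC/C(C)=C/CC/C(C)=C/CCc1ccoc1
F7 | step 6 | (2S,4E,8E,12E)-15-(furan-3-yl)-N-methoxy-2-(4-methoxybenzyloxy)-N,4,8,12-tetramethylpentadeca-4,8,12-trienamide | CON(C)C(=O)[C@@H](OCc1ccc(OC)cc1)C/C(C)=C/CC/C(C)=C/CC/C(C)=C/CCc1ccoc1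
F8 | step 6 | (4S,6E,10E,14E)-17-(furan-3-yl)-4-(4-methoxybenzyloxy)-6,10,14-trimethylheptadeca-6,10,14-trien-3-one | CCC(=O)[C@@H](OCc1ccc(OC)cc1)C/C(C)=C/CC/C(C)=C/CC/C(C)=C/CCc1ccoc1
F9 | step 5 | (3R,4E,6E,10E,14E)-17-(furan-3-yl)-6,10,14-trimethylheptadeca-4,6,10,14-tetraen-3-ol | CC[C@@H](O)/C=C/C(C)=C/CC/C(C)=C/CC/C(C)=C/CCc1ccoc1
F10 | step 5 | (3R,4R,5R,6E,10E,14E)-4,5-epoxy-17-(furan-3-yl)-6,10,14-trimethylheptadeca-6,10,14-trien-3-ol | CC[C@@H](O)[C@H]1O[C@@H]1/C(C)=C/CC/C(C)=C/CC/C(C)=C/CCc2ccoc2
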